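**Plan**
- Numbering: furanone O1, C2(=O), C3(H), C4, C5(H2); side chain C1' (carbinol) to C17', with the hydroxymethyl group on C4'.
- Retrosynthetic cuts, in order: (a) the C3–C2 bond of the furanone, giving acyclic (E)-iodoalkene methyl carbonate 20; (b) C4–C1', giving aldehyde 13, ethyl propiolate and iodide; (c) the sp2–sp3 bond C4'–C5', giving alkenyl iodide 9 and tetraene 3 (from farnesol).
- Forward: the chain is assembled first (B-alkyl Suzuki–Miyaura coupling), then the aldehyde, then a three-component β-iodo aldol, reduction and carbonate formation; the only ring is closed in the penultimate step, and desilylation ends the route.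
- Enabling feature: C3 and the C5H2–O1 arm are cis on the ring double bond C3=C4, and C4 bears no hydrogen. An alkenyl anion at C3 therefore reaches a carbonate carbonyl on O1 through a five-membered transition state; the carbonate protects O1 and supplies C2.
- Stereochemistry: C1' (R) from the catalyst-controlled three-component aldol; 3'E from hydroxyl-directed trans-hydrostannation, iodination and retentive coupling; 7'E and 11'E from (2E,6E)-farnesol; the cis relation of C3 and C5 from the Z-selective iodo aldol.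

Key step: step 13

Assumption: the sense of induction in step 9 is taken from the usual binding model of oxazaborolidinium-activated aldehydes; should it prove opposite, the antipodal catalyst (from (R)-diphenylprolinol) is used and nothing else changes.

**Step 1**
Reactants: 1 (2E,6E)-farnesol
Product: 2 (2E,6E)-farnesal
Conditions: MnO2 (excess), CH2Cl2, rt
Reagents that add atoms: none
Why: Heterogeneous MnO2 oxidation is selective for the allylic alcohol and should not isomerise the 2E double bond (allylic oxidation).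

**Step 2**
Reactants: 2 (2E,6E)-farnesal
Product: 3 (3E,7E)-4,8,12-trimethyltrideca-1,3,7,11-tetraene
Conditions: Ph3PCH3Br, KOt-Bu, THF, 0 °C to rt
Reagents that add atoms: methyltriphenylphosphonium bromide, C[P+](c1ccccc1)(c1ccccc1)c1ccccc1.[Br-]
Why: Wittig methylenation of the enal with the non-stabilised ylide should give the terminal diene and leave the trisubstituted double bonds untouched.

**Step 3**
Reactants: 4 tert-butyl(but-3-yn-1-yloxy)dimethylsilane
Product: 6 5-[(tert-butyldimethylsilyl)oxy]pent-2-yn-1-ol, via lithium acetylide 5 (not isolated)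
Conditions: n-BuLi, THF, −78 °C; (CH2O)n, −78 °C to rt; aq. NH4Cl
Reagents that add atoms: paraformaldehyde (as formaldehyde), C=O
Why: Deprotonation of the terminal alkyne and addition of the lithium acetylide to formaldehyde is a standard acetylide hydroxymethylation.

**Step 4**
Reactants: 6 5-[(tert-butyldimethylsilyl)oxy]pent-2-yn-1-ol
Product: 8 (Z)-5-[(tert-butyldimethylsilyl)oxy]-2-iodopent-2-en-1-ol, via alkenylstannane 7 (not isolated)
Conditions: Bu3SnH, [Cp*RuCl]4 (cat.), CH2Cl2, rt; then I2, 0 °C; aq. Na2S2O3/KF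
Reagents that add atoms: iodine, I-I
Why: Hydroxyl-directed ruthenium-catalysed trans-hydrostannation should place tin on the alkyne carbon next to the free propargylic OH with hydrogen anti to it, and iododestannylation with retention then fixes the (Z)-2-iodoalkenol geometry (H cis to CH2OH).

**Step 5**
Reactants: 8 (Z)-5-[(tert-butyldimethylsilyl)oxy]-2-iodopent-2-en-1-ol
Product: 9 (Z)-5-[(tert-butyldimethylsilyl)oxy]-1-[(tert-butyldiphenylsilyl)oxy]-2-iodopent-2-ene
Conditions: TBDPSCl, imidazole, CH2Cl2, 0 °C to rt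
Reagents that add atoms: tert-butyl(chloro)diphenylsilane, CC(C)(C)[Si](Cl)(c1ccccc1)c1ccccc1
Why: Standard silylation of the primary allylic alcohol installs a robust silyl ether that is orthogonal to the primary TBS ether.

**Step 6**
Reactants: 3 (3E,7E)-4,8,12-trimethyltrideca-1,3,7,11-tetraene; 9 (Z)-5-[(tert-butyldimethylsilyl)oxy]-1-[(tert-butyldiphenylsilyl)oxy]-2-iodopent-2-ene
Product: 11 (E)-5-[(tert-butyldimethylsilyl)oxy]-1-[(tert-butyldiphenylsilyl)oxy]-2-[(3E,7E)-4,8,12-trimethyltrideca-3,7,11-trien-1-yl]pent-2-ene, via B-alkyl borane 10 (not isolated)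
Conditions: 3, 9-BBN, THF, 0 °C to rt; then 9, Pd(dppf)Cl2 (cat.), AsPh3, Cs2CO3, DMF/H2O, rt
Reagents that add atoms: none
Why: 9-BBN should hydroborate only the monosubstituted diene terminus at its terminal carbon, and B-alkyl Suzuki–Miyaura coupling of the primary alkylborane with the alkenyl iodide proceeds with retention, which sets the 3'E trisubstituted alkene.

**Step 7**
Reactants: 11 (E)-5-[(tert-butyldimethylsilyl)oxy]-1-[(tert-butyldiphenylsilyl)oxy]-2-[(3E,7E)-4,8,12-trimethyltrideca-3,7,11-trien-1-yl]pent-2-ene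
Product: 12 (E)-5-[(tert-butyldiphenylsilyl)oxy]-4-[(3E,7E)-4,8,12-trimethyltrideca-3,7,11-trien-1-yl]pent-3-en-1-ol
Conditions: PPTS, MeOH/CH2Cl2, 0 °C to rt
Reagents that add atoms: none
Why: Mild acid-catalysed methanolysis cleaves a primary TBS ether much faster than a TBDPS ether (selective desilylation).

**Step 8**
Reactants: 12 (E)-5-[(tert-butyldiphenylsilyl)oxy]-4-[(3E,7E)-4,8,12-trimethyltrideca-3,7,11-trien-1-yl]pent-3-en-1-ol
Product: 13 (E)-5-[(tert-butyldiphenylsilyl)oxy]-4-[(3E,7E)-4,8,12-trimethyltrideca-3,7,11-trien-1-yl]pent-3-enal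
Conditions: Dess–Martin periodinane, NaHCO3, CH2Cl2, 0 °C; used at once
Reagents that add atoms: none
Why: Buffered Dess–Martin oxidation should give the β,γ-unsaturated aldehyde without moving the double bond into conjugation.

**Step 9**
Reactants: 13 (E)-5-[(tert-butyldiphenylsilyl)oxy]-4-[(3E,7E)-4,8,12-trimethyltrideca-3,7,11-trien-1-yl]pent-3-enal; 14 ethyl propiolate
Product: 17 ethyl (2Z)-2-{(1R,3E)-5-[(tert-butyldiphenylsilyl)oxy]-1-hydroxy-4-[(3E,7E)-4,8,12-trimethyltrideca-3,7,11-trien-1-yl]pent-3-en-1-yl}-3-iodoprop-2-enoate, via silyl allenolate 15 (not isolated), via trimethylsilyl ether 16 (not isolated)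
Conditions: 14, Me3SiI, B-o-tolyl oxazaborolidinium triflimide from (S)-α,α-diphenylprolinol (cat., activated by HNTf2), EtCN, −78 °C; then 1 M HCl, THF, 0 °C
Reagents that add atoms: iodotrimethylsilane, C[Si](C)(C)I
Why: Conjugate addition of iodide from Me3SiI to the ynoate gives β-iodo allenolate 15, which adds through its central carbon to the catalyst-bound aldehyde (three-component β-iodo Morita–Baylis–Hillman-type aldol); the chiral Lewis acid blocks one formyl face so that Si-face attack sets (R)-C1', and approach anti to iodine gives the Z-iodoacrylate.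

**Step 10**
Reactants: 17 ethyl (2Z)-2-{(1R,3E)-5-[(tert-butyldiphenylsilyl)oxy]-1-hydroxy-4-[(3E,7E)-4,8,12-trimethyltrideca-3,7,11-trien-1-yl]pent-3-en-1-yl}-3-iodoprop-2-enoate
Product: 18 ethyl (2Z)-2-{(1R,3E)-1-[(tert-butyldimethylsilyl)oxy]-5-[(tert-butyldiphenylsilyl)oxy]-4-[(3E,7E)-4,8,12-trimethyltrideca-3,7,11-trien-1-yl]pent-3-en-1-yl}-3-iodoprop-2-enoate
Conditions: TBSOTf, 2,6-lutidine, CH2Cl2, −78 to 0 °C
Reagents that add atoms: tert-butyldimethylsilyl trifluoromethanesulfonate, CC(C)(C)[Si](C)(C)OS(=O)(=O)C(F)(F)F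
Why: Silylation of the secondary allylic alcohol with a silyl triflate (standard protection) prevents alkoxide chemistry at C1' in steps 11 to 13 and leaves the stereocentre untouched.

**Step 11**
Reactants: 18 ethyl (2Z)-2-{(1R,3E)-1-[(tert-butyldimethylsilyl)oxy]-5-[(tert-butyldiphenylsilyl)oxy]-4-[(3E,7E)-4,8,12-trimethyltrideca-3,7,11-trien-1-yl]pent-3-en-1-yl}-3-iodoprop-2-enoate
Product: 19 (2E)-2-{(1R,3E)-1-[(tert-butyldimethylsilyl)oxy]-5-[(tert-butyldiphenylsilyl)oxy]-4-[(3E,7E)-4,8,12-trimethyltrideca-3,7,11-trien-1-yl]pent-3-en-1-yl}-3-iodoprop-2-en-1-ol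
Conditions: i-Bu2AlH, CH2Cl2, −78 °C; aq. potassium sodium tartrate
Reagents that add atoms: none
Why: 1,2-Reduction of the α,β-unsaturated ester by i-Bu2AlH at low temperature should leave the alkenyl iodide and both silyl ethers intact (the descriptor changes to 2E only because the priorities change).

**Step 12**
Reactants: 19 (2E)-2-{(1R,3E)-1-[(tert-butyldimethylsilyl)oxy]-5-[(tert-butyldiphenylsilyl)oxy]-4-[(3E,7E)-4,8,12-trimethyltrideca-3,7,11-trien-1-yl]pent-3-en-1-yl}-3-iodoprop-2-en-1-ol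
Product: 20 (2E)-2-{(1R,3E)-1-[(tert-butyldimethylsilyl)oxy]-5-[(tert-butyldiphenylsilyl)oxy]-4-[(3E,7E)-4,8,12-trimethyltrideca-3,7,11-trien-1-yl]pent-3-en-1-yl}-3-iodoprop-2-en-1-yl methyl carbonate
Conditions: ClCO2Me, pyridine, DMAP (cat.), CH2Cl2, 0 °C
Reagents that add atoms: methyl chloroformate, COC(Cl)=O
Why: Acylation of the primary allylic alcohol with a chloroformate installs the carbonyl carbon that becomes C2 of the lactone (carbonate formation).

**Step 13**
Reactants: 20 (2E)-2-{(1R,3E)-1-[(tert-butyldimethylsilyl)oxy]-5-[(tert-butyldiphenylsilyl)oxy]-4-[(3E,7E)-4,8,12-trimethyltrideca-3,7,11-trien-1-yl]pent-3-en-1-yl}-3-iodoprop-2-en-1-yl methyl carbonate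
Product: 22 4-{(1R,3E)-1-[(tert-butyldimethylsilyl)oxy]-5-[(tert-butyldiphenylsilyl)oxy]-4-[(3E,7E)-4,8,12-trimethyltrideca-3,7,11-trien-1-yl]pent-3-en-1-yl}furan-2(5H)-one, via alkenyllithium 21 (not isolated)
Conditions: t-BuLi (2.1 equiv), Et2O/THF, −78 °C; AcOH, −78 °C to rt
Reagents that add atoms: none
Why: Iodine–lithium exchange at the alkenyl iodide, which is faster than addition of t-BuLi to a carbonate at −78 °C, gives alkenyllithium 21, whose carbanionic C3 is held cis to the CH2–O–C(=O)OMe arm across C3=C4 and adds to the carbonate carbonyl C2; the tetrahedral lithium alkoxide then loses methoxide to give the lactone. The closest known reaction type is the Parham cyclisation (halogen–metal exchange followed by intramolecular acyl substitution), here the alkenyl counterpart of the phthalide-forming variant and equally describable as an anionic 1,4-O-to-C carboxyl transfer. The five-membered ring O1–C2–C3–C4–C5 closes by a 5-exo-trig attack on the carbonyl group, forming the C3–C2 bond. No new stereocentre is formed: C1' is not involved, and an alkenyllithium bearing an α-hydrogen is configurationally stable at this temperature, so the cis relation of C3 and C5 set in step 9 is carried into the ring. The step needs chemoselectivity (exchange before carbonyl addition, secured by the rate of exchange and by the second equivalent of t-BuLi consuming t-BuI) and site selectivity (only the carbonate on the cis arm is within reach, while the silyloxy group on C1' is trans to lithium and cannot undergo retro-Brook silyl migration). Both modes of collapse of the tetrahedral intermediate, loss of methoxide or ring opening to a Z-configured γ-alkoxido enoate that relactonises on work-up, converge on 22.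

**Step 14**
Reactants: 22 4-{(1R,3E)-1-[(tert-butyldimethylsilyl)oxy]-5-[(tert-butyldiphenylsilyl)oxy]-4-[(3E,7E)-4,8,12-trimethyltrideca-3,7,11-trien-1-yl]pent-3-en-1-yl}furan-2(5H)-one
Product: 23 hippolide C
Conditions: HF·pyridine, pyridine, THF, 0 °C to rt
Reagents that add atoms: none
Why: Buffered fluoride cleaves both silyl ethers under mildly acidic conditions that should neither open nor isomerise the butenolide nor touch C1' (global desilylation).

**Compound list**
1 | (2E,6E)-farnesol | CC(C)=CCC/C(C)=C/CC/C(C)=C/CO | starting material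
2 | (2E,6E)-farnesal | CC(C)=CCC/C(C)=C/CC/C(C)=C/C=O | intermediate
3 | (3E,7E)-4,8,12-trimethyltrideca-1,3,7,11-tetraene | CC(C)=CCC/C(C)=C/CC/C(C)=C/C=C | intermediate
4 | tert-butyl(but-3-yn-1-yloxy)dimethylsilane | C#CCCO[Si](C)(C)C(C)(C)C | starting material
5 | lithium acetylide of 4 (not isolated) | [Li]C#CCCO[Si](C)(C)C(C)(C)C | intermediate
6 | 5-[(tert-butyldimethylsilyl)oxy]pent-2-yn-1-ol | OCC#CCCO[Si](C)(C)C(C)(C)C | intermediate
7 | (Z)-5-[(tert-butyldimethylsilyl)oxy]-2-(tributylstannyl)pent-2-en-1-ol (not isolated) | OC/C(=C/CCO[Si](C)(C)C(C)(C)C)[Sn](CCCC)(CCCC)CCCC | intermediate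
8 | (Z)-5-[(tert-butyldimethylsilyl)oxy]-2-iodopent-2-en-1-ol | OC/C(I)=C/CCO[Si](C)(C)C(C)(C)C | intermediate
9 | (Z)-5-[(tert-butyldimethylsilyl)oxy]-1-[(tert-butyldiphenylsilyl)oxy]-2-iodopent-2-ene | CC(C)(C)[Si](OC/C(I)=C/CCO[Si](C)(C)C(C)(C)C)(c1ccccc1)c1ccccc1 | intermediate
10 | B-[(3E,7E)-4,8,12-trimethyltrideca-3,7,11-trien-1-yl]-9-borabicyclo[3.3.1]nonane (not isolated) | CC(C)=CCC/C(C)=C/CC/C(C)=C/CCB1C2CCCC1CCC2 | intermediate
11 | (E)-5-[(tert-butyldimethylsilyl)oxy]-1-[(tert-butyldiphenylsilyl)oxy]-2-[(3E,7E)-4,8,12-trimethyltrideca-3,7,11-trien-1-yl]pent-2-ene | CC(C)=CCC/C(C)=C/CC/C(C)=C/CC/C(=C\CCO[Si](C)(C)C(C)(C)C)CO[Si](c1ccccc1)(c1ccccc1)C(C)(C)C | intermediate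
12 | (E)-5-[(tert-butyldiphenylsilyl)oxy]-4-[(3E,7E)-4,8,12-trimethyltrideca-3,7,11-trien-1-yl]pent-3-en-1-ol | CC(C)=CCC/C(C)=C/CC/C(C)=C/CC/C(=C\CCO)CO[Si](c1ccccc1)(c1ccccc1)C(C)(C)C | intermediate
13 | (E)-5-[(tert-butyldiphenylsilyl)oxy]-4-[(3E,7E)-4,8,12-trimethyltrideca-3,7,11-trien-1-yl]pent-3-enal | CC(C)=CCC/C(C)=C/CC/C(C)=C/CC/C(=C\CC=O)CO[Si](c1ccccc1)(c1ccccc1)C(C)(C)C | intermediate
14 | ethyl propiolate | C#CC(=O)OCC | starting material
15 | 1-ethoxy-3-iodo-1-[(trimethylsilyl)oxy]propa-1,2-diene (silyl allenolate; not isolated) | CCOC(O[Si](C)(C)C)=C=CI | intermediate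
16 | O-trimethylsilyl ether of 17 (not isolated) | CC(C)=CCC/C(C)=C/CC/C(C)=C/CC/C(=C\C[C@@H](O[Si](C)(C)C)/C(=C/I)C(=O)OCC)CO[Si](c1ccccc1)(c1ccccc1)C(C)(C)C | intermediate
17 | ethyl (2Z)-2-{(1R,3E)-5-[(tert-butyldiphenylsilyl)oxy]-1-hydroxy-4-[(3E,7E)-4,8,12-trimethyltrideca-3,7,11-trien-1-yl]pent-3-en-1-yl}-3-iodoprop-2-enoate | CC(C)=CCC/C(C)=C/CC/C(C)=C/CC/C(=C\C[C@@H](O)/C(=C/I)C(=O)OCC)CO[Si](c1ccccc1)(c1ccccc1)C(C)(C)C | intermediate
18 | ethyl (2Z)-2-{(1R,3E)-1-[(tert-butyldimethylsilyl)oxy]-5-[(tert-butyldiphenylsilyl)oxy]-4-[(3E,7E)-4,8,12-trimethyltrideca-3,7,11-trien-1-yl]pent-3-en-1-yl}-3-iodoprop-2-enoate | CC(C)=CCC/C(C)=C/CC/C(C)=C/CC/C(=C\C[C@@H](O[Si](C)(C)C(C)(C)C)/C(=C/I)C(=O)OCC)CO[Si](c1ccccc1)(c1ccccc1)C(C)(C)C | intermediate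
19 | (2E)-2-{(1R,3E)-1-[(tert-butyldimethylsilyl)oxy]-5-[(tert-butyldiphenylsilyl)oxy]-4-[(3E,7E)-4,8,12-trimethyltrideca-3,7,11-trien-1-yl]pent-3-en-1-yl}-3-iodoprop-2-en-1-ol | CC(C)=CCC/C(C)=C/CC/C(C)=C/CC/C(=C\C[C@@H](O[Si](C)(C)C(C)(C)C)/C(=C/I)CO)CO[Si](c1ccccc1)(c1ccccc1)C(C)(C)C | intermediate
20 | (2E)-2-{(1R,3E)-1-[(tert-butyldimethylsilyl)oxy]-5-[(tert-butyldiphenylsilyl)oxy]-4-[(3E,7E)-4,8,12-trimethyltrideca-3,7,11-trien-1-yl]pent-3-en-1-yl}-3-iodoprop-2-en-1-yl methyl carbonate | CC(C)=CCC/C(C)=C/CC/C(C)=C/CC/C(=C\C[C@@H](O[Si](C)(C)C(C)(C)C)/C(=C/I)COC(=O)OC)CO[Si](c1ccccc1)(c1ccccc1)C(C)(C)C | intermediate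
21 | alkenyllithium from 20, lithium in place of iodine (not isolated) | CC(C)=CCC/C(C)=C/CC/C(C)=C/CC/C(=C\C[C@@H](O[Si](C)(C)C(C)(C)C)/C(=C/[Li])COC(=O)OC)CO[Si](c1ccccc1)(c1ccccc1)C(C)(C)C | intermediate
22 | 4-{(1R,3E)-1-[(tert-butyldimethylsilyl)oxy]-5-[(tert-butyldiphenylsilyl)oxy]-4-[(3E,7E)-4,8,12-trimethyltrideca-3,7,11-trien-1-yl]pent-3-en-1-yl}furan-2(5H)-one | CC(C)=CCC/C(C)=C/CC/C(C)=C/CC/C(=C\C[C@@H](O[Si](C)(C)C(C)(C)C)C1=CC(=O)OC1)CO[Si](c1ccccc1)(c1ccccc1)C(C)(C)C | intermediate
23 | hippolide C, 4-[(1R,3E,7E,11E)-1-hydroxy-4-(hydroxymethyl)-8,12,16-trimethylheptadeca-3,7,11,15-tetraen-1-yl]furan-2(5H)-one | CC(C)=CCC/C(C)=C/CC/C(C)=C/CC/C(=C\C[C@@H](O)C1=CC(=O)OC1)CO | target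

**Summary**
Total steps: 14. Longest linear sequence: 12 steps (4 to 23, steps 3 to 14); the farnesol branch (steps 1 and 2) joins at step 6.

Steps most likely to fail:

1. Step 13 (key step). What may go wrong: t-BuLi adds to the carbonate carbonyl, or the alkenyllithium is protonated before ring closure, so that iodine is lost without cyclisation. Fallback: the route leaves at iodo alcohol 19 and returns at 22 by palladium-catalysed carbonylative lactonisation (Pd(PPh3)2Cl2, CO 1 atm, Et3N, THF, 50 °C). Zerovalent palladium inserts into the C–I bond, CO inserts, and the cis CH2OH captures the acylpalladium; the ring then closes through the acyl–oxygen bond and no carbonate is needed. No compound outside the list is made (F0).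

2. Step 9. What may go wrong: the Lewis acid moves the β,γ-double bond of 13 into conjugation, or facial selectivity is poor for this unbranched aliphatic aldehyde. Fallback (resolution in place of asymmetric catalysis), leaving at 13 and 14 and returning at 17: MgI2 in CH2Cl2 at 0 °C gives the racemic (Z)-β-iodo aldol adduct F1; Ac2O, pyridine and DMAP give the racemic acetate F2. A lipase (serine hydrolase class, for example the lipase from Burkholderia cepacia) in pH 7 phosphate buffer/MTBE should hydrolyse the (R)-acetate preferentially, by the empirical size rule for secondary alcohols with the acrylate arm as the large group. This returns (R)-alcohol 17 and leaves the (S)-acetate F3, which is separated.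

3. Step 6. What may go wrong: transmetalation of the B-alkyl borane to the α-branched alkenylpalladium is slow, and protodehalogenation of the iodide competes. Fallback (carbometalation of the alkyne in place of cross-coupling), leaving at 3 and 6 and returning at 11: borane 10 from 3 is oxidised (NaOH, H2O2) to homofarnesol F4, which is converted by the Appel reaction (CBr4, PPh3) into homofarnesyl bromide F5 and then (Mg, THF) into homofarnesylmagnesium bromide F6. Copper-catalysed anti-carbomagnesiation of the magnesium alkoxide of 6 (CuI cat., THF, reflux) delivers the alkyl group to the carbinol-proximal alkyne carbon while the alkoxide chelates magnesium; protonation gives (E)-allylic alcohol F7. TBDPSCl and imidazole then give 11.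

**Further compounds**
F0 | step 13 | none | none
F1 | step 9 | racemic ethyl (2Z)-2-{(3E)-5-[(tert-butyldiphenylsilyl)oxy]-1-hydroxy-4-[(3E,7E)-4,8,12-trimethyltrideca-3,7,11-trien-1-yl]pent-3-en-1-yl}-3-iodoprop-2-enoate | CC(C)=CCC/C(C)=C/CC/C(C)=C/CC/C(=C\CC(O)/C(=C/I)C(=O)OCC)CO[Si](c1ccccc1)(c1ccccc1)C(C)(C)C
F2 | step 9 | racemic O-acetate of F1 | CC(C)=CCC/C(C)=C/CC/C(C)=C/CC/C(=C\CC(OC(C)=O)/C(=C/I)C(=O)OCC)CO[Si](c1ccccc1)(c1ccccc1)C(C)(C)C
F3 | step 9 | (S)-acetate left by the lipase, ethyl (2Z)-2-{(1S,3E)-1-acetoxy-5-[(tert-butyldiphenylsilyl)oxy]-4-[(3E,7E)-4,8,12-trimethyltrideca-3,7,11-trien-1-yl]pent-3-en-1-yl}-3-iodoprop-2-enoate | CC(C)=CCC/C(C)=C/CC/C(C)=C/CC/C(=C\C[C@H](OC(C)=O)/C(=C/I)C(=O)OCC)CO[Si](c1ccccc1)(c1ccccc1)C(C)(C)C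
F4 | step 6 | (3E,7E)-homofarnesol, (3E,7E)-4,8,12-trimethyltrideca-3,7,11-trien-1-ol | CC(C)=CCC/C(C)=C/CC/C(C)=C/CCO
F5 | step 6 | (3E,7E)-homofarnesyl bromide | CC(C)=CCC/C(C)=C/CC/C(C)=C/CCBr
F6 | step 6 | (3E,7E)-homofarnesylmagnesium bromide | CC(C)=CCC/C(C)=C/CC/C(C)=C/CC[Mg]Br
F7 | step 6 | (E)-5-[(tert-butyldimethylsilyl)oxy]-2-[(3E,7E)-4,8,12-trimethyltrideca-3,7,11-trien-1-yl]pent-2-en-1-ol | CC(C)=CCC/C(C)=C/CC/C(C)=C/CC/C(=C\CCO[Si](C)(C)C(C)(C)C)CO
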